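Everything rests on cutting the C1–C1′ bond and remaking it by an Ireland–Claisen rearrangement in ring A. The feature exploited is the 1,3 relationship between C1, the side-chain carbon, and C3, the carbonyl carbon that a Robinson annulation leaves in ring A: an arylacetate on a 3β allylic oxygen across a C1=C2 alkene is tethered so that its α-carbon can reach only the hindered β face of C1, beside quaternary C10 and syn to the C14 methyl. In one operation the step forms C1–C1′, sets C1 and C1′ together and moves the alkene to C2=C3. Its precursor is a trans-fused 15-nor-eudesm-1-ene with the 3β (2,4,6-trimethoxyphenyl)acetate, a 4α silyl ether and a silylated C11 carbinol.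

Key step: step 13

Remark: commercial (+)-dihydrocarvone carries some of its C2 epimer, which is harmless because C2 is planarised in the enamine before it becomes the quaternary C10.

Numbering in names: eudesmane numbering is used. Ring A is C1–C5 plus C10 and ring B is C5–C10. C14 is the methyl on C10 (β), C11 the carbinol carbon on C7 (β), C15 the methylene carbon on C4, and C1′ the benzylic carbon on C1. The β face is the face of C14; "15-nor" means C15 is absent.

Step 1
Reactants: 1 (+)-dihydrocarvone; 2 (R)-1-phenylethylamine; 3 methyl vinyl ketone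
Product: 6 (2S,5R)-2-methyl-2-(3-oxobutyl)-5-(prop-1-en-2-yl)cyclohexan-1-one, via chiral imine 4 (not isolated), via Michael adduct imine 5 (not isolated)
Conditions: 2, toluene, reflux (Dean–Stark); then 3, THF, 40 °C; then 20% aq. AcOH, rt
Reagents that add atoms: water (O)
Why: Chiral-imine Michael addition, in which the more substituted secondary enamine tautomer of 4 adds to 3 through a compact hydrogen-transfer-assisted transition state on the face left open by the (R)-1-phenylethyl group; this should set the quaternary carbon (later C10) as S with its methyl cis to the isopropenyl group, overriding the bias of plain base-mediated annulation toward the C10 epimer, and hydrolysis then returns the ring ketone.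

Step 2
Reactants: 6 (2S,5R)-2-methyl-2-(3-oxobutyl)-5-(prop-1-en-2-yl)cyclohexan-1-one
Product: 7 (4aS,7R)-4a-methyl-7-(prop-1-en-2-yl)-4,4a,5,6,7,8-hexahydronaphthalen-2(3H)-one
Conditions: NaOMe, MeOH, 60 °C
Reagents that add atoms: none
Why: Intramolecular aldol condensation, the ring-closing half of the Robinson annulation, should form ring A as the C4=C5 enone with the C3 carbonyl; C10 is quaternary and C7 is not enolisable, so both centres stay as set.

Step 3
Reactants: 7 (4aS,7R)-4a-methyl-7-(prop-1-en-2-yl)-4,4a,5,6,7,8-hexahydronaphthalen-2(3H)-one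
Product: 8 11-hydroxy-15-nor-eudesm-4-en-3-one
Conditions: Co(acac)2 (20 mol %), PhSiH3, O2 (1 atm), THF, rt
Reagents that add atoms: dioxygen (O=O)
Why: Mukaiyama hydration, in which Markovnikov hydrogen-atom transfer to the 1,1-disubstituted isopropenyl alkene and capture by O2 should give the tertiary C11 alcohol while the electron-poor trisubstituted enone alkene is left alone; no stereocentre is formed.

Step 4
Reactants: 8 11-hydroxy-15-nor-eudesm-4-en-3-one
Product: 9 11-(triethylsilyloxy)-15-nor-eudesm-4-en-3-one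
Conditions: Et3SiCl, imidazole, DMAP (cat.), DMF, 40 °C
Reagents that add atoms: chlorotriethylsilane (CC[Si](Cl)(CC)CC)
Why: Nucleophile-catalysed silylation masks the tertiary C11 alcohol, the only protic site, before the dissolving-metal step; the conditions do not enolise the enone.

Step 5
Reactants: 9 11-(triethylsilyloxy)-15-nor-eudesm-4-en-3-one
Product: 11 3-(trimethylsilyloxy)-11-(triethylsilyloxy)-15-nor-5α-eudesm-3-ene, via lithium enolate 10 (not isolated)
Conditions: Li (2.2 equiv), NH3 (l), t-BuOH (1 equiv), THF, −78 °C; NH3 evaporated; then Me3SiCl, Et3N, THF, 0 °C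
Reagents that add atoms: chlorotrimethylsilane (C[Si](C)(C)Cl)
Why: Birch-type dissolving-metal reduction of the enone with reductive enolate trapping, in which axial protonation of C5 anti to the axial C14 methyl should give the trans ring fusion (5α-H) and O-silylation fixes the enolate regiospecifically between C3 and C4.

Step 6
Reactants: 11 3-(trimethylsilyloxy)-11-(triethylsilyloxy)-15-nor-5α-eudesm-3-ene
Product: 13 4α-hydroxy-11-(triethylsilyloxy)-15-nor-5α-eudesman-3-one, via 4α-trimethylsilyloxy ketone 12 (not isolated)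
Conditions: m-CPBA, NaHCO3, CH2Cl2, −20 → 0 °C; then citric acid, MeOH, rt
Reagents that add atoms: m-chloroperoxybenzoic acid (O=C(OO)c1cccc(Cl)c1)
Why: Rubottom oxidation, in which the peracid should attack the C3=C4 enol ether on the α face because the axial C14 methyl shields C4β; silyl shift and mild methanolysis then give the equatorial 4α carbinol (a temporary centre) without cleaving the tertiary triethylsilyl ether.

Step 7
Reactants: 13 4α-hydroxy-11-(triethylsilyloxy)-15-nor-5α-eudesman-3-one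
Product: 14 4α-(tert-butyldimethylsilyloxy)-11-(triethylsilyloxy)-15-nor-5α-eudesman-3-one
Conditions: t-BuMe2SiCl, imidazole, DMF, rt
Reagents that add atoms: tert-butylchlorodimethylsilane (CC(C)(C)[Si](C)(C)Cl)
Why: Silyl ether formation on the secondary C4 carbinol under mildly basic conditions that should not enolise the α-ketol, so the 4α configuration and the position of the carbonyl are kept.

Step 8
Reactants: 14 4α-(tert-butyldimethylsilyloxy)-11-(triethylsilyloxy)-15-nor-5α-eudesman-3-one
Product: 16 4α-(tert-butyldimethylsilyloxy)-11-(triethylsilyloxy)-15-nor-5α-eudesm-1-en-3-one, via silyl enol ether 15 (not isolated)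
Conditions: LiN(iPr)2, Me3SiCl, THF, −78 °C (in situ trapping); then Pd(OAc)2 (1.1 equiv), MeCN, rt
Reagents that add atoms: none
Why: Kinetic deprotonation should occur at the open C2 methylene and not at the C4 methine (silyloxy-bearing, its axial hydrogen lying under C14); Saegusa–Ito oxidation of the silyl enol ether by divalent palladium then gives the C1=C2 enone by β-hydride loss from C1.

Step 9
Reactants: 16 4α-(tert-butyldimethylsilyloxy)-11-(triethylsilyloxy)-15-nor-5α-eudesm-1-en-3-one
Product: 17 4α-(tert-butyldimethylsilyloxy)-11-(triethylsilyloxy)-15-nor-5α-eudesm-1-en-3β-ol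
Conditions: NaBH4, CeCl3·7H2O, MeOH, −78 → −40 °C
Reagents that add atoms: none
Why: Luche 1,2-reduction, in which axial hydride delivery to C3 on the α face should give the equatorial 3β alcohol trans to the equatorial 4α silyl ether; low temperature and a neutral work-up guard against silyl migration between the two oxygens.

Step 10
Reactants: 18 1,3,5-trimethoxybenzene; 19 ethyl chlorooxoacetate
Product: 20 ethyl 2-oxo-2-(2,4,6-trimethoxyphenyl)acetate
Conditions: AlCl3, CH2Cl2, −10 → 0 °C
Reagents that add atoms: none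
Why: Friedel–Crafts acylation of the highly activated arene by the acid chloride end of 19; the three ring positions are equivalent, the product is deactivated toward a second acylation, and low temperature limits ortho demethylation.

Step 11
Reactants: 20 ethyl 2-oxo-2-(2,4,6-trimethoxyphenyl)acetate
Product: 22 2,4,6-trimethoxyphenylacetic acid, via hydrazone salt 21 (not isolated)
Conditions: N2H4·H2O, KOH, diethylene glycol, 130 °C then 195 °C; then aq. HCl
Reagents that add atoms: potassium hydroxide ([K+].[OH-])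
Why: Wolff–Kishner reduction, in which saponification, hydrazone formation at the activated keto group and base-induced loss of dinitrogen should turn the aryl ketone into the benzylic methylene; the electron-rich methyl ethers resist hydroxide.

Step 12
Reactants: 17 4α-(tert-butyldimethylsilyloxy)-11-(triethylsilyloxy)-15-nor-5α-eudesm-1-en-3β-ol; 22 2,4,6-trimethoxyphenylacetic acid
Product: 23 3β-[(2,4,6-trimethoxyphenyl)acetoxy]-4α-(tert-butyldimethylsilyloxy)-11-(triethylsilyloxy)-15-nor-5α-eudesm-1-ene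
Conditions: DCC, DMAP (cat.), CH2Cl2, 0 °C → rt
Reagents that add atoms: none
Why: Steglich esterification acylates the C3 oxygen without touching the C3–O bond, so the 3β configuration needed for the chirality transfer is retained.

Step 13
Reactants: 23 3β-[(2,4,6-trimethoxyphenyl)acetoxy]-4α-(tert-butyldimethylsilyloxy)-11-(triethylsilyloxy)-15-nor-5α-eudesm-1-ene
Product: 27 (2S)-2-(2,4,6-trimethoxyphenyl)-2-[4α-(tert-butyldimethylsilyloxy)-11-(triethylsilyloxy)-15-nor-5α-eudesm-2-en-1β-yl]acetic acid, via potassium enolate 24 (not isolated), via (Z)-silyl ketene acetal 25 (not isolated), via trimethylsilyl ester 26 (not isolated)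
Conditions: KN(SiMe3)2, toluene–THF, −78 °C; Me3SiCl, −78 °C → rt, then 70 °C; then aq. citric acid, THF, rt
Reagents that add atoms: none
Why: Enolisation of the arylacetate and O-silylation should give the (Z)-silyl ketene acetal 25 (aryl cis to the silyloxy group), which on warming undergoes a concerted suprafacial [3,3]-sigmatropic shift in which the C3–O bond breaks as the C1–C1′ bond forms and the alkene moves to C2=C3, and hydrolysis of the silyl ester 26 then frees the acid. The closest known reaction type is the Ireland–Claisen rearrangement of cyclohex-2-enyl esters with 1,3-chirality transfer across the ring, here stretched to a 2,6-disubstituted arylacetate and a terminus beside a quaternary carbon. No ring is closed. C1 (S, side chain β and equatorial) is controlled by the 3β C–O bond, because the acetal carbon stays tied to the β oxygen and can reach only the β face of C1; C1′ (S) is controlled by the acetal geometry acting through a boat-like six-atom array, the chair being excluded because it would hold the acetal carbon and its silyloxy group over ring A against the axial C14 methyl. Within the boat the C1′ substituent cis to the ring oxygen points over C10 and C14, so the (Z)-acetal should place hydrogen there and the aryl group outward, which is the selectivity the step needs and which Z-selective enolisation of the arylacetate by KN(SiMe3)2 secures. Ring A must leave its half-chair to turn the equatorial 3β C–O bond axial, which is why mild heating is planned.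

Step 14
Reactants: 27 (2S)-2-(2,4,6-trimethoxyphenyl)-2-[4α-(tert-butyldimethylsilyloxy)-11-(triethylsilyloxy)-15-nor-5α-eudesm-2-en-1β-yl]acetic acid
Product: 28 (2S)-2-(2,4,6-trimethoxyphenyl)-2-[4α-(tert-butyldimethylsilyloxy)-11-(triethylsilyloxy)-15-nor-5α-eudesm-2-en-1β-yl]ethan-1-ol
Conditions: LiAlH4, THF, 0 → 40 °C; then H2O, 15% aq. NaOH
Reagents that add atoms: none
Why: Hydride reduction of the carboxylic acid through its aluminium carboxylate, which cannot enolise, should give the primary alcohol with C1′ intact; the silyl ethers and the ring alkene are inert.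

Step 15
Reactants: 28 (2S)-2-(2,4,6-trimethoxyphenyl)-2-[4α-(tert-butyldimethylsilyloxy)-11-(triethylsilyloxy)-15-nor-5α-eudesm-2-en-1β-yl]ethan-1-ol
Product: 29 (2S)-2-(2,4,6-trimethoxyphenyl)-2-[4α-(tert-butyldimethylsilyloxy)-11-(triethylsilyloxy)-15-nor-5α-eudesm-2-en-1β-yl]acetaldehyde
Conditions: Dess–Martin periodinane, NaHCO3, CH2Cl2, 0 °C
Reagents that add atoms: none
Why: Dess–Martin oxidation is fast and near neutral, so the α-aryl aldehyde should form without epimerising C1′; it is taken on at once.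

Step 16
Reactants: 29 (2S)-2-(2,4,6-trimethoxyphenyl)-2-[4α-(tert-butyldimethylsilyloxy)-11-(triethylsilyloxy)-15-nor-5α-eudesm-2-en-1β-yl]acetaldehyde
Product: 30 1β-[(1S)-3-methyl-1-(2,4,6-trimethoxyphenyl)but-2-en-1-yl]-4α-(tert-butyldimethylsilyloxy)-11-(triethylsilyloxy)-15-nor-5α-eudesm-2-ene
Conditions: i-PrPPh3I, KN(SiMe3)2, THF, 0 °C; then 29, −78 → 0 °C
Reagents that add atoms: isopropyltriphenylphosphonium iodide (CC(C)[P+](c1ccccc1)(c1ccccc1)c1ccccc1.[I-])
Why: Wittig olefination with the lithium-free non-stabilised ylide, in which carbonyl addition at low temperature should outrun removal of the hindered C1′ hydrogen, whose enolisation is further disfavoured by allylic strain with the 2,6-dimethoxyaryl group.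

Step 17
Reactants: 30 1β-[(1S)-3-methyl-1-(2,4,6-trimethoxyphenyl)but-2-en-1-yl]-4α-(tert-butyldimethylsilyloxy)-11-(triethylsilyloxy)-15-nor-5α-eudesm-2-ene
Product: 31 1β-[(1S)-3-methyl-1-(2,4,6-trimethoxyphenyl)butyl]-4α-(tert-butyldimethylsilyloxy)-11-(triethylsilyloxy)-15-nor-5α-eudesmane
Conditions: H2 (3 atm), PtO2, EtOAc, rt
Reagents that add atoms: none
Why: Catalytic hydrogenation saturates the ring C2=C3 alkene and the side-chain alkene without creating a stereocentre; platinum in a neutral aprotic solvent is preferred to palladium to suppress double-bond migration through C1′ or C1 and solvolysis of the silyl ethers.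

Step 18
Reactants: 31 1β-[(1S)-3-methyl-1-(2,4,6-trimethoxyphenyl)butyl]-4α-(tert-butyldimethylsilyloxy)-11-(triethylsilyloxy)-15-nor-5α-eudesmane
Product: 32 1β-[(1S)-3-methyl-1-(2,4,6-trimethoxyphenyl)butyl]-15-nor-5α-eudesmane-4α,11-diol
Conditions: Bu4NF, THF, 60 °C
Reagents that add atoms: none
Why: Fluoride-driven desilylation should free the secondary C4 and tertiary C11 alcohols; with no alkene, carbonyl or acid-labile group left, the forcing basic conditions are harmless.

Step 19
Reactants: 32 1β-[(1S)-3-methyl-1-(2,4,6-trimethoxyphenyl)butyl]-15-nor-5α-eudesmane-4α,11-diol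
Product: 33 11-hydroxy-1β-[(1S)-3-methyl-1-(2,4,6-trimethoxyphenyl)butyl]-15-nor-5α-eudesman-4-one
Conditions: Dess–Martin periodinane, NaHCO3, CH2Cl2, rt
Reagents that add atoms: none
Why: Dess–Martin oxidation converts only the secondary C4 carbinol, since the tertiary C11 alcohol has no carbinol hydrogen; the near-neutral medium should leave the trans fusion at C5 untouched.

Step 20
Reactants: 33 11-hydroxy-1β-[(1S)-3-methyl-1-(2,4,6-trimethoxyphenyl)butyl]-15-nor-5α-eudesman-4-one
Product: 34 1β-[(1S)-3-methyl-1-(2,4,6-trimethoxyphenyl)butyl]-5α-eudesm-4(15)-en-11-ol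
Conditions: Ph3PCH3Br, KOt-Bu, THF, rt; then 33, rt → 50 °C (ylide in excess)
Reagents that add atoms: methyltriphenylphosphonium bromide (C[P+](c1ccccc1)(c1ccccc1)c1ccccc1.[Br-])
Why: Wittig methylenation installs C15, one equivalent of ylide resting on the C11 alkoxide; carbonyl addition should outpace enolisation toward C5, and the trans-fused ketone is in any case the more stable C5 epimer.

Step 21
Reactants: 34 1β-[(1S)-3-methyl-1-(2,4,6-trimethoxyphenyl)butyl]-5α-eudesm-4(15)-en-11-ol
Product: 37 1β-[(1S)-1-(3-formyl-2,4,6-trimethoxyphenyl)-3-methylbutyl]-5α-eudesm-4(15)-en-11-ol, via aryllithium 35 (not isolated), via formamide adduct 36 (not isolated)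
Conditions: n-BuLi (2.5 equiv), TMEDA, THF, 0 °C; DMF, −78 °C → rt; H2O
Reagents that add atoms: N,N-dimethylformamide (CN(C)C=O)
Why: Directed ortho-metalation at a ring carbon flanked by two methoxy groups (after deprotonation of the C11 alcohol) and formylation with DMF; the two free ring positions are interchanged by rotation about the C1′–aryl bond, and no acid meets the tertiary alcohol or the exocyclic alkene.

Step 22
Reactants: 37 1β-[(1S)-1-(3-formyl-2,4,6-trimethoxyphenyl)-3-methylbutyl]-5α-eudesm-4(15)-en-11-ol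
Product: 41 1β-[(1S)-1-(3,5-diformyl-2,4,6-trimethoxyphenyl)-3-methylbutyl]-5α-eudesm-4(15)-en-11-ol, via amino alkoxide 38 (not isolated), via lithiated amino alkoxide 39 (not isolated), via formamide adduct 40 (not isolated)
Conditions: LiN(CH2CH2)2NMe (from 1-methylpiperazine, n-BuLi; 2.2 equiv), THF, −20 °C; n-BuLi, TMEDA, −20 → 0 °C; DMF, −78 °C → rt; H2O
Reagents that add atoms: N,N-dimethylformamide (CN(C)C=O)
Why: In situ protection of the aldehyde as its α-amino alkoxide shields it from the alkyllithium; directed ortho-metalation of the last ring C–H between two methoxy groups and DMF formylation follow, and aqueous work-up should release both formyl groups.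

Step 23
Reactants: 41 1β-[(1S)-1-(3,5-diformyl-2,4,6-trimethoxyphenyl)-3-methylbutyl]-5α-eudesm-4(15)-en-11-ol
Product: 42 macrocarpal H
Conditions: LiSC6H4-4-Me (from 4-methylbenzenethiol, n-BuLi; excess), DMPU, 120 °C; then cold 0.5 M aq. HCl
Reagents that add atoms: none
Why: Nucleophilic SN2 O-demethylation by the soft thiolate, each methoxy group being ortho or para to formyl groups so that the phenoxides are good leaving groups; thiolate addition to the aldehydes is reversible, and with no Lewis or strong protic acid in the reaction the tertiary alcohol and the exocyclic alkene should survive.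

Compound list
1 | (+)-dihydrocarvone, (2R,5R)-2-methyl-5-(prop-1-en-2-yl)cyclohexan-1-one | C[C@@H]1CC[C@H](CC1=O)C(C)=C | starting material
2 | (R)-1-phenylethylamine | C[C@@H](N)c1ccccc1 | starting material
3 | methyl vinyl ketone | C=CC(C)=O | starting material
4 | N-[(R)-1-phenylethyl]imine of 1 (reacts as its secondary enamine tautomer) | C[C@@H]1CC[C@H](CC1=N[C@H](C)c1ccccc1)C(C)=C | intermediate
5 | N-[(R)-1-phenylethyl]imine at the ring carbonyl of 6 | CC(=O)CC[C@]1(C)CC[C@@H](C(C)=C)CC1=N[C@H](C)c1ccccc1 | intermediate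
6 | (2S,5R)-2-methyl-2-(3-oxobutyl)-5-(prop-1-en-2-yl)cyclohexan-1-one | CC(=O)CC[C@]1(C)CC[C@@H](C(C)=C)CC1=O | intermediate
7 | (4aS,7R)-4a-methyl-7-(prop-1-en-2-yl)-4,4a,5,6,7,8-hexahydronaphthalen-2(3H)-one (15-nor-eudesma-4,11-dien-3-one) | O=C1CC[C@]2(C)CC[C@@H](C(C)=C)CC2=C1 | intermediate
8 | 11-hydroxy-15-nor-eudesm-4-en-3-one (10β-methyl, 7β-(2-hydroxypropan-2-yl)) | O=C1CC[C@]2(C)CC[C@@H](C(C)(C)O)CC2=C1 | intermediate
9 | 11-(triethylsilyloxy)-15-nor-eudesm-4-en-3-one | O=C1CC[C@]2(C)CC[C@@H](C(C)(C)O[Si](CC)(CC)CC)CC2=C1 | intermediate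
10 | lithium 11-(triethylsilyloxy)-15-nor-5α-eudesm-3-en-3-olate | [Li]OC=1CC[C@]2(C)CC[C@@H](C(C)(C)O[Si](CC)(CC)CC)C[C@H]2C=1 | intermediate
11 | 3-(trimethylsilyloxy)-11-(triethylsilyloxy)-15-nor-5α-eudesm-3-ene | C[Si](C)(C)OC=1CC[C@]2(C)CC[C@@H](C(C)(C)O[Si](CC)(CC)CC)C[C@H]2C=1 | intermediate
12 | 4α-(trimethylsilyloxy)-11-(triethylsilyloxy)-15-nor-5α-eudesman-3-one | O=C1CC[C@]2(C)CC[C@@H](C(C)(C)O[Si](CC)(CC)CC)C[C@H]2[C@@H]1O[Si](C)(C)C | intermediate
13 | 4α-hydroxy-11-(triethylsilyloxy)-15-nor-5α-eudesman-3-one | O=C1CC[C@]2(C)CC[C@@H](C(C)(C)O[Si](CC)(CC)CC)C[C@H]2[C@@H]1O | intermediate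
14 | 4α-(tert-butyldimethylsilyloxy)-11-(triethylsilyloxy)-15-nor-5α-eudesman-3-one | O=C1CC[C@]2(C)CC[C@@H](C(C)(C)O[Si](CC)(CC)CC)C[C@H]2[C@@H]1O[Si](C)(C)C(C)(C)C | intermediate
15 | 4α-(tert-butyldimethylsilyloxy)-3-(trimethylsilyloxy)-11-(triethylsilyloxy)-15-nor-5α-eudesm-2-ene | C[Si](C)(C)OC1=CC[C@]2(C)CC[C@@H](C(C)(C)O[Si](CC)(CC)CC)C[C@H]2[C@@H]1O[Si](C)(C)C(C)(C)C | intermediate
16 | 4α-(tert-butyldimethylsilyloxy)-11-(triethylsilyloxy)-15-nor-5α-eudesm-1-en-3-one | O=C1C=C[C@]2(C)CC[C@@H](C(C)(C)O[Si](CC)(CC)CC)C[C@H]2[C@@H]1O[Si](C)(C)C(C)(C)C | intermediate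
17 | 4α-(tert-butyldimethylsilyloxy)-11-(triethylsilyloxy)-15-nor-5α-eudesm-1-en-3β-ol | O[C@H]1C=C[C@]2(C)CC[C@@H](C(C)(C)O[Si](CC)(CC)CC)C[C@H]2[C@@H]1O[Si](C)(C)C(C)(C)C | intermediate
18 | 1,3,5-trimethoxybenzene | COc1cc(OC)cc(OC)c1 | starting material
19 | ethyl chlorooxoacetate | CCOC(=O)C(=O)Cl | starting material
20 | ethyl 2-oxo-2-(2,4,6-trimethoxyphenyl)acetate | CCOC(=O)C(=O)c1c(OC)cc(OC)cc1OC | intermediate
21 | potassium 2-hydrazinylidene-2-(2,4,6-trimethoxyphenyl)acetate | NN=C(C(=O)[O-])c1c(OC)cc(OC)cc1OC.[K+] | intermediate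
22 | 2,4,6-trimethoxyphenylacetic acid | COc1cc(OC)c(CC(=O)O)c(OC)c1 | intermediate
23 | 3β-[(2,4,6-trimethoxyphenyl)acetoxy]-4α-(tert-butyldimethylsilyloxy)-11-(triethylsilyloxy)-15-nor-5α-eudesm-1-ene | COc1cc(OC)c(CC(=O)O[C@H]2C=C[C@]3(C)CC[C@@H](C(C)(C)O[Si](CC)(CC)CC)C[C@H]3[C@@H]2O[Si](C)(C)C(C)(C)C)c(OC)c1 | intermediate
24 | (Z)-potassium enolate of 23 (aryl cis to OK) | COc1cc(OC)c(/C=C(\O[K])O[C@H]2C=C[C@]3(C)CC[C@@H](C(C)(C)O[Si](CC)(CC)CC)C[C@H]3[C@@H]2O[Si](C)(C)C(C)(C)C)c(OC)c1 | intermediate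
25 | (Z)-trimethylsilyl ketene acetal of 23 (aryl cis to OSiMe3) | COc1cc(OC)c(/C=C(\O[Si](C)(C)C)O[C@H]2C=C[C@]3(C)CC[C@@H](C(C)(C)O[Si](CC)(CC)CC)C[C@H]3[C@@H]2O[Si](C)(C)C(C)(C)C)c(OC)c1 | intermediate
26 | trimethylsilyl ester of 27 | CC(C)(C)[Si](C)(C)O[C@@H]1C=C[C@@H]([C@H](C(=O)O[Si](C)(C)C)c3c(OC)cc(OC)cc3OC)[C@]2(C)CC[C@@H](C(C)(C)O[Si](CC)(CC)CC)C[C@@H]12 | intermediate
27 | (2S)-2-(2,4,6-trimethoxyphenyl)-2-[4α-(tert-butyldimethylsilyloxy)-11-(triethylsilyloxy)-15-nor-5α-eudesm-2-en-1β-yl]acetic acid | CC(C)(C)[Si](C)(C)O[C@@H]1C=C[C@@H]([C@H](C(=O)O)c3c(OC)cc(OC)cc3OC)[C@]2(C)CC[C@@H](C(C)(C)O[Si](CC)(CC)CC)C[C@@H]12 | intermediate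
28 | (2S)-2-(2,4,6-trimethoxyphenyl)-2-[4α-(tert-butyldimethylsilyloxy)-11-(triethylsilyloxy)-15-nor-5α-eudesm-2-en-1β-yl]ethan-1-ol | CC(C)(C)[Si](C)(C)O[C@@H]1C=C[C@@H]([C@H](CO)c3c(OC)cc(OC)cc3OC)[C@]2(C)CC[C@@H](C(C)(C)O[Si](CC)(CC)CC)C[C@@H]12 | intermediate
29 | (2S)-2-(2,4,6-trimethoxyphenyl)-2-[4α-(tert-butyldimethylsilyloxy)-11-(triethylsilyloxy)-15-nor-5α-eudesm-2-en-1β-yl]acetaldehyde | CC(C)(C)[Si](C)(C)O[C@@H]1C=C[C@@H]([C@H](C=O)c3c(OC)cc(OC)cc3OC)[C@]2(C)CC[C@@H](C(C)(C)O[Si](CC)(CC)CC)C[C@@H]12 | intermediate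
30 | 1β-[(1S)-3-methyl-1-(2,4,6-trimethoxyphenyl)but-2-en-1-yl]-4α-(tert-butyldimethylsilyloxy)-11-(triethylsilyloxy)-15-nor-5α-eudesm-2-ene | CC(C)(C)[Si](C)(C)O[C@@H]1C=C[C@@H]([C@H](C=C(C)C)c3c(OC)cc(OC)cc3OC)[C@]2(C)CC[C@@H](C(C)(C)O[Si](CC)(CC)CC)C[C@@H]12 | intermediate
31 | 1β-[(1S)-3-methyl-1-(2,4,6-trimethoxyphenyl)butyl]-4α-(tert-butyldimethylsilyloxy)-11-(triethylsilyloxy)-15-nor-5α-eudesmane | CC(C)(C)[Si](C)(C)O[C@@H]1CC[C@@H]([C@H](CC(C)C)c3c(OC)cc(OC)cc3OC)[C@]2(C)CC[C@@H](C(C)(C)O[Si](CC)(CC)CC)C[C@@H]12 | intermediate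
32 | 1β-[(1S)-3-methyl-1-(2,4,6-trimethoxyphenyl)butyl]-15-nor-5α-eudesmane-4α,11-diol | O[C@@H]1CC[C@@H]([C@H](CC(C)C)c3c(OC)cc(OC)cc3OC)[C@]2(C)CC[C@@H](C(C)(C)O)C[C@@H]12 | intermediate
33 | 11-hydroxy-1β-[(1S)-3-methyl-1-(2,4,6-trimethoxyphenyl)butyl]-15-nor-5α-eudesman-4-one | O=C1CC[C@@H]([C@H](CC(C)C)c3c(OC)cc(OC)cc3OC)[C@]2(C)CC[C@@H](C(C)(C)O)C[C@@H]12 | intermediate
34 | 1β-[(1S)-3-methyl-1-(2,4,6-trimethoxyphenyl)butyl]-5α-eudesm-4(15)-en-11-ol (deformyl macrocarpal H trimethyl ether) | C=C1CC[C@@H]([C@H](CC(C)C)c2c(OC)cc(OC)cc2OC)[C@]2(C)CC[C@@H](C(C)(C)O)C[C@@H]12 | intermediate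
35 | dilithio derivative of 34 (C11 lithium alkoxide, lithium on the aryl carbon between two methoxy groups) | C=C1CC[C@@H]([C@H](CC(C)C)c2c(OC)cc(OC)c([Li])c2OC)[C@]2(C)CC[C@@H](C(C)(C)O[Li])C[C@@H]12 | intermediate
36 | lithium α-(dimethylamino)alkoxide from 35 and DMF | C=C1CC[C@@H]([C@H](CC(C)C)c2c(OC)cc(OC)c(C(O[Li])N(C)C)c2OC)[C@]2(C)CC[C@@H](C(C)(C)O[Li])C[C@@H]12 | intermediate
37 | 1β-[(1S)-1-(3-formyl-2,4,6-trimethoxyphenyl)-3-methylbutyl]-5α-eudesm-4(15)-en-11-ol | C=C1CC[C@@H]([C@H](CC(C)C)c2c(OC)cc(OC)c(C=O)c2OC)[C@]2(C)CC[C@@H](C(C)(C)O)C[C@@H]12 | intermediate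
38 | lithium α-(4-methylpiperazin-1-yl)alkoxide of 37 (C11 lithium alkoxide) | C=C1CC[C@@H]([C@H](CC(C)C)c2c(OC)cc(OC)c(C(O[Li])N3CCN(C)CC3)c2OC)[C@]2(C)CC[C@@H](C(C)(C)O[Li])C[C@@H]12 | intermediate
39 | ring-lithiated 38 (lithium on the last aryl C–H carbon) | C=C1CC[C@@H]([C@H](CC(C)C)c2c(OC)c([Li])c(OC)c(C(O[Li])N3CCN(C)CC3)c2OC)[C@]2(C)CC[C@@H](C(C)(C)O[Li])C[C@@H]12 | intermediate
40 | lithium α-(dimethylamino)alkoxide from 39 and DMF | C=C1CC[C@@H]([C@H](CC(C)C)c2c(OC)c(C(O[Li])N(C)C)c(OC)c(C(O[Li])N3CCN(C)CC3)c2OC)[C@]2(C)CC[C@@H](C(C)(C)O[Li])C[C@@H]12 | intermediate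
41 | 1β-[(1S)-1-(3,5-diformyl-2,4,6-trimethoxyphenyl)-3-methylbutyl]-5α-eudesm-4(15)-en-11-ol (macrocarpal H trimethyl ether) | C=C1CC[C@@H]([C@H](CC(C)C)c2c(OC)c(C=O)c(OC)c(C=O)c2OC)[C@]2(C)CC[C@@H](C(C)(C)O)C[C@@H]12 | intermediate
42 | macrocarpal H, 1β-[(1S)-1-(3,5-diformyl-2,4,6-trihydroxyphenyl)-3-methylbutyl]-5α-eudesm-4(15)-en-11-ol (C1 S, C5 S, C7 R, C10 S) | C=C1CC[C@@H]([C@H](CC(C)C)c2c(O)c(C=O)c(O)c(C=O)c2O)[C@]2(C)CC[C@@H](C(C)(C)O)C[C@@H]12 | target

Total step count: 23 (steps 1–9 and 12–23 in the main line, steps 10–11 for the arylacetic acid).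
Longest linear sequence: 21 steps, from 1 to 42.

Steps most likely to fail

Step 13. What may go wrong: no sigmatropic shift at accessible temperatures because ring A resists tilting the equatorial 3β C–O bond into an axial position, so that the silyl ketene acetal fragments or is C-silylated instead; or loss of C1′ control through a competing chair pathway. The fallback is a Johnson–Claisen rearrangement, which forms the ketene acetal without an enolate; it sets out from 17 and comes back at 28. Bought 2,4,6-trimethoxyphenylacetonitrile would be taken by the Pinner reaction (HCl, MeOH, Et2O, 0 °C) to methyl 2-(2,4,6-trimethoxyphenyl)acetimidate hydrochloride F1, and by methanolysis (MeOH, rt) to the trimethyl orthoester 1,3,5-trimethoxy-2-(2,2,2-trimethoxyethyl)benzene F2. Heating 17 with F2 and catalytic propionic acid in xylene at 140 °C with removal of methanol should give, by alkoxy exchange, loss of methanol and [3,3] shift, the methyl ester of 27 F3. Because the ketene acetal geometry equilibrates under these conditions, the same boat with the aryl group turned away from C14 should be the productive one. LiAlH4 (THF, 0 °C) would then reduce F3 to 28.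

Step 16. What may go wrong: enolisation of the α-aryl aldehyde by the basic ylide, eroding C1′, or failure of the bulky ylide to add to the congested carbonyl. The fallback replaces olefination by carbonyl addition and radical deoxygenation; it sets out from 29 and comes back at 31. The weakly basic organocerium reagent from i-PrMgCl and CeCl3 (THF, −78 °C) should add to 29 to give the secondary alcohol 1β-[(1S)-2-hydroxy-3-methyl-1-(2,4,6-trimethoxyphenyl)butyl]-4α-(tert-butyldimethylsilyloxy)-11-(triethylsilyloxy)-15-nor-5α-eudesm-2-ene F4 (either carbinol epimer serves). NaH, CS2 and then MeI would convert it into the S-methyl xanthate of that alcohol F5. Barton–McCombie deoxygenation (Bu3SnH, AIBN, toluene, 90 °C) would give 1β-[(1S)-3-methyl-1-(2,4,6-trimethoxyphenyl)butyl]-4α-(tert-butyldimethylsilyloxy)-11-(triethylsilyloxy)-15-nor-5α-eudesm-2-ene F6. Hydrogenation of F6 under the conditions of step 17 (H2, PtO2, EtOAc) gives 31.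

Step 9. What may go wrong: poor facial selectivity, with equatorial hydride delivery from the β face steered by the neighbouring 4α silyl ether, or 1,2-silyl migration between the C4 and C3 oxygens. The fallback inverts C3 at the esterification instead of relying on a selective reduction; it sets out from 16 and comes back at 23. The reduction would be accepted as it falls, or driven with the bulky hydride LiBH(s-Bu)3 (THF, −78 °C), toward 4α-(tert-butyldimethylsilyloxy)-11-(triethylsilyloxy)-15-nor-5α-eudesm-1-en-3α-ol F7. F7 would be coupled with acid 22 under Mitsunobu conditions (PPh3, DIAD, toluene, 0 °C → rt), and displacement with inversion at C3 should give 23 directly. Attack at C1 instead of C3 is disfavoured because C1 is neopentyl.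

Further compounds
F1 | step 13 | methyl 2-(2,4,6-trimethoxyphenyl)acetimidate hydrochloride | COC(=N)Cc1c(OC)cc(OC)cc1OC.Cl
F2 | step 13 | 1,3,5-trimethoxy-2-(2,2,2-trimethoxyethyl)benzene | COc1cc(OC)c(CC(OC)(OC)OC)c(OC)c1
F3 | step 13 | methyl ester of 27 | CC(C)(C)[Si](C)(C)O[C@@H]1C=C[C@@H]([C@H](C(=O)OC)c3c(OC)cc(OC)cc3OC)[C@]2(C)CC[C@@H](C(C)(C)O[Si](CC)(CC)CC)C[C@@H]12
F4 | step 16 | 1β-[(1S)-2-hydroxy-3-methyl-1-(2,4,6-trimethoxyphenyl)butyl]-4α-(tert-butyldimethylsilyloxy)-11-(triethylsilyloxy)-15-nor-5α-eudesm-2-ene | CC(C)(C)[Si](C)(C)O[C@@H]1C=C[C@@H]([C@H](C(O)C(C)C)c3c(OC)cc(OC)cc3OC)[C@]2(C)CC[C@@H](C(C)(C)O[Si](CC)(CC)CC)C[C@@H]12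
F5 | step 16 | S-methyl xanthate of F4 | CC(C)(C)[Si](C)(C)O[C@@H]1C=C[C@@H]([C@H](C(OC(=S)SC)C(C)C)c3c(OC)cc(OC)cc3OC)[C@]2(C)CC[C@@H](C(C)(C)O[Si](CC)(CC)CC)C[C@@H]12
F6 | step 16 | 1β-[(1S)-3-methyl-1-(2,4,6-trimethoxyphenyl)butyl]-4α-(tert-butyldimethylsilyloxy)-11-(triethylsilyloxy)-15-nor-5α-eudesm-2-ene | CC(C)(C)[Si](C)(C)O[C@@H]1C=C[C@@H]([C@H](CC(C)C)c3c(OC)cc(OC)cc3OC)[C@]2(C)CC[C@@H](C(C)(C)O[Si](CC)(CC)CC)C[C@@H]12
F7 | step 9 | 4α-(tert-butyldimethylsilyloxy)-11-(triethylsilyloxy)-15-nor-5α-eudesm-1-en-3α-ol | O[C@@H]1C=C[C@]2(C)CC[C@@H](C(C)(C)O[Si](CC)(CC)CC)C[C@H]2[C@@H]1O[Si](C)(C)C(C)(C)C
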